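## Retrosynthetic overview
1. Ring A (enoate δ-lactone) comes from a sulfoxide elimination after lactonisation. Its C–C bond at the spiro carbon comes from a Mukaiyama aldol with acetone. The ring B carbinol comes from an alkoxide-directed methyl transfer.
2. Ring B (cyclohexane) comes from indium allylation of a ring C carbaldehyde with bromide 21, followed by ring-closing metathesis.
3. Ring C (cyclopentane) and the quaternary carbon shared by rings B, C and D come from propargylation next to the ketone, then a 5-exo-dig formyl-alkyne carbocyclisation.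
4. Ring D (bicyclo[2.2.2]octanone) and the ring E carbons come from the key fragment union. The dienolate of enone 6 adds to methyl acrylate in an intermolecular Michael reaction, and a second Michael reaction closes the bridge.
5. Enone 6 comes from (R)-carvone, whose isopropenyl group acts as a traceless control element. Ring order: D, E, C, B, A.

Assumption: centres that are planarised again later (noted as mixtures) are drawn without configuration. LDA, LiHMDS, KHMDS and the stannane of step 3 are bought as such.

## Route

Step 1
Reactants: 1 (R)-(−)-carvone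
Product: 2 (5R,6R)-6-(hydroxymethyl)carvone (CH2OH trans to isopropenyl)
Conditions: LDA, THF, −78 °C; CH2O (gas), −78 °C; H2O
Reagents that add atoms: formaldehyde, C=O
Why: The kinetic cross-conjugated lithium enolate undergoes an aldol addition to monomeric formaldehyde at the alpha-prime carbon, anti to the neighbouring isopropenyl group, which sets the trans relationship.

Step 2
Reactants: 2 (5R,6R)-6-(hydroxymethyl)carvone
Product: 3 TBS ether of 2
Conditions: TBSCl, imidazole, DMF, 0 °C to rt
Reagents that add atoms: tert-butyldimethylsilyl chloride, CC(C)(C)[Si](C)(C)Cl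
Why: Mild silylation of the primary alcohol blocks retro-aldol and dehydration of the β-hydroxy ketone and touches no stereocentre.

Step 3
Reactants: 3 TBS ether of 2
Product: 4 tertiary allylic alcohol (carbinol epimers)
Conditions: Bu3SnCH2OCH2OMe, n-BuLi, THF, −78 °C; then 3, −78 °C; H2O
Reagents that add atoms: tributyl[(methoxymethoxy)methyl]stannane, CCCC[Sn](CCCC)(CCCC)COCOC
Why: Tin–lithium exchange gives an alkoxymethyllithium that adds 1,2 to the enone carbonyl, and the new carbinol centre is destroyed in the next step.

Step 4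
Reactants: 4 tertiary allylic alcohol
Product: 5 transposed enone (4,5-trans 4-(TBSOCH2)-3-(MOMOCH2)-2-methyl-5-isopropenylcyclohex-2-enone)
Conditions: pyridinium chlorochromate [C5H5NH][CrO3Cl], CH2Cl2, rt
Reagents that add atoms: pyridinium chlorochromate, [O-][Cr](=O)(=O)Cl.c1cc[nH+]cc1
Why: In the Dauben–Michno oxidative allylic transposition the chromate ester shifts in a [3,3] sense and is oxidised to the β-substituted enone, leaving both ring stereocentres untouched.

Step 5
Reactants: 5 transposed enone
Product: 6 6-methyl enone (epimers at the new methyl-bearing carbon)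
Conditions: LDA, THF, −78 °C; MeI, −78 to 0 °C
Reagents that add atoms: iodomethane, CI
Why: This is a kinetic alpha-prime enolate alkylation, and the epimer ratio does not matter because this carbon is planarised in step 6.

Step 6
Reactants: 6 6-methyl enone; 7 methyl acrylate
Product: 9 bicyclo[2.2.2]octanone keto ester (ester syn to the ketone bridge), via mono-Michael lithium ester enolate 8 (not isolated)
Conditions: LiHMDS, THF, −78 °C; 7, −78 °C to rt; H2O
Reagents that add atoms: none
Why: This is a tandem intermolecular Michael and ring-closing Michael reaction. The cross-conjugated dienolate attacks acrylate anti to the adjacent isopropenyl group, and the lithium-chelated ester enolate closes onto the enone on the same face. This sets both bridgeheads and the endo ester centre.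

Step 7
Reactants: 9 bicyclo[2.2.2]octanone keto ester
Product: 11 de-isopropenylated keto ester, via methoxy hydroperoxide 10 (not isolated)
Conditions: O3, MeOH, −78 °C; then PhSH, FeSO4·7H2O, −78 °C to rt
Reagents that add atoms: ozone, [O-][O+]=O; methanol, CO (both stay only in intermediate 10)
Why: In this hydrodealkenylation FeSO4 reduces the Criegee-derived hydroperoxide to an alkoxy radical, which loses methyl acetate by β-scission. The ring radical then takes hydrogen from the thiol, and the only alkene present is the one to be removed.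

Step 8
Reactants: 11 de-isopropenylated keto ester
Product: 12 propargylated keto ester
Conditions: KHMDS (1.05 equiv), THF, −78 °C; propargyl bromide, −78 to 0 °C
Reagents that add atoms: propargyl bromide, C#CCBr
Why: The ketone has only one enolisable position, so the enolate alkylation is regiospecific. The endo ester shields one face, so the electrophile enters from the face turned toward the CH(CH2OTBS)–CH2 bridge and sets the quaternary centre.

Step 9
Reactants: 12 propargylated keto ester
Product: 13 hydroxy keto γ-lactone (ring E closed)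
Conditions: 3 M aq. HCl (cat.), THF, 50 °C
Reagents that add atoms: none
Why: Acid hydrolysis removes the MOM and TBS groups, and the freed bridgehead carbinol lactonises onto the nearby endo ester. The other primary alcohol cannot reach that ester.

Step 10
Reactants: 13 hydroxy keto γ-lactone
Product: 14 keto lactone aldehyde
Conditions: Dess–Martin periodinane, CH2Cl2, rt
Reagents that add atoms: none
Why: This neutral Dess–Martin oxidation of the primary alcohol gives an alpha centre that is consumed in the next step.

Step 11
Reactants: 14 keto lactone aldehyde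
Product: 15 isotwistane aldehyde with exocyclic methylene (ring C closed)
Conditions: Cu(OTf)2 (5 mol %), PPh3 (20 mol %), cyclohexylamine (20 mol %), 1,2-dichloroethane, 60 °C
Reagents that add atoms: none
Why: In this Conia-ene-type 5-exo-dig carbocyclisation the enamine of the alpha-branched aldehyde attacks the copper-activated alkyne. The short tether allows attack from one face only, which fixes the new quaternary centre.

Step 12
Reactants: 15 isotwistane aldehyde
Product: 16 vinyl diene
Conditions: Ph3PCH3Br, KHMDS, THF, 0 °C; then 15, −78 to 0 °C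
Reagents that add atoms: methyltriphenylphosphonium bromide, C[P+](c1ccccc1)(c1ccccc1)c1ccccc1.[Br-]
Why: This is a Wittig methylenation of a non-enolisable aldehyde, and the hindered ketone and the lactone do not react under these conditions.

Step 13
Reactants: 16 vinyl diene
Product: 17 spiro-epoxide
Conditions: mCPBA (1.0 equiv), CH2Cl2, 0 °C
Reagents that add atoms: 3-chloroperbenzoic acid, OOC(=O)c1cccc(Cl)c1
Why: The Prilezhaev epoxidation picks the more electron-rich 1,1-disubstituted alkene over the vinyl group. It comes from the face away from the three-carbon ketone bridge.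

Step 14
Reactants: 17 spiro-epoxide
Product: 18 ring C carbaldehyde
Conditions: BF3·OEt2 (0.3 equiv), CH2Cl2, −78 °C
Reagents that add atoms: none
Why: In the Meinwald rearrangement the 1,2-hydride shift occurs anti to the leaving oxygen, so the formyl group ends on the face of the former epoxide oxygen. The centre also stays epimerisable, and only this epimer can later close ring B.

Step 15
Reactants: 19 methyl (phenylsulfanyl)acetate; 20 (E)-1,4-dibromobut-2-ene
Product: 21 methyl (E)-6-bromo-2-(phenylsulfanyl)hex-4-enoate (racemic)
Conditions: NaH, THF, 0 °C; 20 (3 equiv), 0 °C to rt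
Reagents that add atoms: none
Why: The sulfur-stabilised ester enolate undergoes SN2 monoalkylation with excess dibromide, and its stereocentre is removed in step 22.

Step 16
Reactants: 18 ring C carbaldehyde; 21 methyl (E)-6-bromo-2-(phenylsulfanyl)hex-4-enoate
Product: 22 branched homoallylic alcohol (diastereomer mixture)
Conditions: In powder, THF/H2O 3:1, rt
Reagents that add atoms: none
Why: The Barbier-type indium carbonyl allylation is aldehyde-selective and reacts at the γ-carbon, and the two new centres are both erased in step 18.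

Step 17
Reactants: 22 branched homoallylic alcohol
Product: 23 ring B cyclohexenol (mixture)
Conditions: second-generation Hoveyda–Grubbs catalyst RuCl2(=CH-C6H4-2-OiPr)(SIMes) (5 mol %), toluene, 80 °C
Reagents that add atoms: none
Why: Ring-closing metathesis of two monosubstituted alkenes forms a six-membered ring, and the cis disposition of both arms on ring C allows closure.

Step 18
Reactants: 23 ring B cyclohexenol
Product: 25 conjugated ring B enone, via β,γ-unsaturated ketone 24 (not isolated)
Conditions: Dess–Martin periodinane, CH2Cl2, rt; filter; DBU (0.2 equiv), CH2Cl2, rt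
Reagents that add atoms: none
Why: Dess–Martin oxidation is followed by base-catalysed alkene migration into conjugation. The ring B/C junction hydrogen equilibrates to the only low-strain cis fusion.

Step 19
Reactants: 25 conjugated ring B enone
Product: 27 β-hydroxy ketone with quaternary future spiro carbon, via dimethylphenylsilyl enol ether 26 (not isolated)
Conditions: [(Ph3P)CuH]6 (3 mol %), PhMe2SiH, toluene, rt; then acetone, TiCl4, CH2Cl2, −78 °C; H2O
Reagents that add atoms: acetone, CC(C)=O; dimethylphenylsilane, C[SiH](C)c1ccccc1 (silicon stays only in intermediate 26)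
Why: Copper hydride conjugate hydrosilylation gives the enol ether regiospecifically. The Mukaiyama aldol then takes acetone axially from the open convex face away from ring E, so the hydroxy-isopropyl group ends cis to the junction hydrogen.

Step 20
Reactants: 27 β-hydroxy ketone
Product: 28 diol ester
Conditions: AlMe3 (4 equiv), CH2Cl2, −78 to 0 °C; aq. Rochelle salt
Reagents that add atoms: trimethylaluminium, C[Al](C)C
Why: This is an alkoxide-directed 1,2-addition. The aluminium alkoxide of the neighbouring carbinol passes methyl to the ketone through a six-membered transition state on its own face, giving methyl cis and hydroxyl trans to that arm. Esters, lactone and the caged ketone stay inert at this temperature.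

Step 21
Reactants: 28 diol ester
Product: 29 α-phenylsulfanyl spiro δ-lactone (ring A closed)
Conditions: PPTS (cat.), benzene, 60 °C
Reagents that add atoms: none
Why: In this acid-catalysed lactonisation the exposed gem-dimethyl carbinol closes faster (Thorpe–Ingold effect) than the ring B hydroxyl buried on the concave face.

Step 22
Reactants: 29 α-phenylsulfanyl spiro δ-lactone
Product: 31 CNP0222978.3, via sulfoxide 30 (not isolated)
Conditions: mCPBA (1.0 equiv), CH2Cl2, −78 °C; then toluene, 110 °C
Reagents that add atoms: 3-chloroperbenzoic acid, OOC(=O)c1cccc(Cl)c1 (oxygen stays only in intermediate 30)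
Why: Sulfide oxidation is followed by thermal sulfoxide syn-elimination. This can only go toward the ring CH2 and installs the enoate under neutral conditions that leave all eight stereocentres alone.

## Compound list
1 | (R)-(−)-carvone | CC1=CC[C@H](CC1=O)C(C)=C | starting material
2 | (5R,6R)-6-(hydroxymethyl)carvone | CC1=CC[C@@H](C(C)=C)[C@H](CO)C1=O | intermediate
3 | TBS ether of 2 | CC1=CC[C@@H](C(C)=C)[C@H](CO[Si](C)(C)C(C)(C)C)C1=O | intermediate
4 | tertiary allylic alcohol (carbinol epimers) | CC1=CC[C@@H](C(C)=C)[C@H](CO[Si](C)(C)C(C)(C)C)C1(O)COCOC | intermediate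
5 | transposed enone | CC1=C(COCOC)[C@@H](CO[Si](C)(C)C(C)(C)C)[C@H](C(C)=C)CC1=O | intermediate
6 | 6-methyl enone (methyl epimers) | CC1=C(COCOC)[C@@H](CO[Si](C)(C)C(C)(C)C)[C@H](C(C)=C)C(C)C1=O | intermediate
7 | methyl acrylate | C=CC(=O)OC | starting material
8 | mono-Michael lithium ester enolate | [Li+].[O-]C(OC)=CC[C@@]1(C)C(=O)C(C)=C(COCOC)[C@@H](CO[Si](C)(C)C(C)(C)C)[C@@H]1C(C)=C | intermediate
9 | bicyclo[2.2.2]octanone keto ester | C[C@]12C[C@H](C(=O)OC)[C@](COCOC)(C(C)C1=O)[C@@H](CO[Si](C)(C)C(C)(C)C)[C@@H]2C(C)=C | intermediate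
10 | methoxy hydroperoxide | C[C@]12C[C@H](C(=O)OC)[C@](COCOC)(C(C)C1=O)[C@@H](CO[Si](C)(C)C(C)(C)C)[C@@H]2C(C)(OC)OO | intermediate
11 | de-isopropenylated keto ester | C[C@]12C[C@H](C(=O)OC)[C@](COCOC)(C(C)C1=O)[C@@H](CO[Si](C)(C)C(C)(C)C)C2 | intermediate
12 | propargylated keto ester | C[C@]12C[C@H](C(=O)OC)[C@](COCOC)([C@@](C)(CC#C)C1=O)[C@@H](CO[Si](C)(C)C(C)(C)C)C2 | intermediate
13 | hydroxy keto γ-lactone | C[C@]12C[C@@H]3C(=O)OC[C@@]3([C@@](C)(CC#C)C1=O)[C@@H](CO)C2 | intermediate
14 | keto lactone aldehyde | C[C@]12C[C@@H]3C(=O)OC[C@@]3([C@@](C)(CC#C)C1=O)[C@@H](C=O)C2 | intermediate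
15 | isotwistane aldehyde with exocyclic methylene | C[C@]12C[C@@H]3C(=O)OC[C@]35[C@@](C)(CC(=C)[C@]5(C=O)C2)C1=O | intermediate
16 | vinyl diene | C[C@]12C[C@@H]3C(=O)OC[C@]35[C@@](C)(CC(=C)[C@]5(C=C)C2)C1=O | intermediate
17 | spiro-epoxide | C[C@]12C[C@@H]3C(=O)OC[C@]35[C@@](C)(C[C@]6(CO6)[C@]5(C=C)C2)C1=O | intermediate
18 | ring C carbaldehyde | C[C@]12C[C@@H]3C(=O)OC[C@]35[C@@](C)(C[C@@H](C=O)[C@]5(C=C)C2)C1=O | intermediate
19 | methyl (phenylsulfanyl)acetate | COC(=O)CSc1ccccc1 | starting material
20 | (E)-1,4-dibromobut-2-ene | BrC/C=C/CBr | starting material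
21 | methyl (E)-6-bromo-2-(phenylsulfanyl)hex-4-enoate | COC(=O)C(Sc1ccccc1)C/C=C/CBr | intermediate
22 | branched homoallylic alcohol (mixture) | C[C@]12C[C@@H]3C(=O)OC[C@]35[C@@](C)(C[C@@H](C(O)C(C=C)CC(Sc6ccccc6)C(=O)OC)[C@]5(C=C)C2)C1=O | intermediate
23 | ring B cyclohexenol (mixture) | C[C@]12C[C@@H]3C(=O)OC[C@]35[C@@](C)(C[C@H]6C(O)C(CC(Sc7ccccc7)C(=O)OC)C=C[C@@]56C2)C1=O | intermediate
24 | β,γ-unsaturated ketone | C[C@]12C[C@@H]3C(=O)OC[C@]35[C@@](C)(C[C@H]6C(=O)C(CC(Sc7ccccc7)C(=O)OC)C=C[C@@]56C2)C1=O | intermediate
25 | conjugated ring B enone | C[C@]12C[C@@H]3C(=O)OC[C@]35[C@@](C)(C[C@H]6C(=O)C(CC(Sc7ccccc7)C(=O)OC)=CC[C@@]56C2)C1=O | intermediate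
26 | dimethylphenylsilyl enol ether | C[C@]12C[C@@H]3C(=O)OC[C@]35[C@@](C)(C[C@H]6C(O[Si](C)(C)c8ccccc8)=C(CC(Sc7ccccc7)C(=O)OC)CC[C@@]56C2)C1=O | intermediate
27 | β-hydroxy ketone | C[C@]12C[C@@H]3C(=O)OC[C@]35[C@@](C)(C[C@H]6C(=O)[C@](CC(Sc7ccccc7)C(=O)OC)(C(C)(C)O)CC[C@@]56C2)C1=O | intermediate
28 | diol ester | C[C@]12C[C@@H]3C(=O)OC[C@]35[C@@](C)(C[C@H]6[C@@](C)(O)[C@](CC(Sc7ccccc7)C(=O)OC)(C(C)(C)O)CC[C@@]56C2)C1=O | intermediate
29 | α-phenylsulfanyl spiro δ-lactone | C[C@]12C[C@@H]3C(=O)OC[C@]35[C@@](C)(C[C@H]6[C@@](C)(O)[C@@]8(CC(Sc7ccccc7)C(=O)OC8(C)C)CC[C@@]56C2)C1=O | intermediate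
30 | sulfoxide | C[C@]12C[C@@H]3C(=O)OC[C@]35[C@@](C)(C[C@H]6[C@@](C)(O)[C@@]8(CC(S(=O)c7ccccc7)C(=O)OC8(C)C)CC[C@@]56C2)C1=O | intermediate
31 | CNP0222978.3 | CC1(C)OC(=O)C=C[C@]12CC[C@@]13C[C@@]4(C)C[C@@H]5C(=O)OC[C@]51[C@@](C)(C[C@H]3[C@@]2(C)O)C4=O | target

## Step count and risks
Total steps: 22. Longest linear sequence: 21 (steps 1–14 and 16–22).

**Step 6.** The second Michael closure must form a quaternary bridgehead next to a substituted carbon, and the two ring substituents sit on opposite faces. The fallback sets out from 6 and comes back at 9. LDA and Me3SiCl turn 6 into the cross-conjugated trimethylsilyl dienol ether F1. Heating this neutral diene with methyl acrylate 7 (toluene, 130 °C, sealed tube) gives, by a concerted endo Diels–Alder reaction anti to the isopropenyl group, the bicyclic silyl enol ether F2. Brief treatment with citric acid in methanol cleaves only the enol ether and gives 9.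

**Step 19.** A tetrasubstituted enol ether has to attack a ketone, and the aldol can revert. The fallback sets out from 25 (through 26, made as in step 19) and comes back at 28. Enol ether 26 is C-acylated irreversibly with acetyl chloride and TiCl4 at −78 °C, on the same convex face, to give the 2-acetyl ketone F3. Excess AlMe3 then adds first to the exposed acetyl group, and the resulting aluminium alkoxide passes a second methyl group to the ring ketone. This gives 28 directly.

**Step 20.** The ring B ketone is flanked by a quaternary and a tertiary carbon. The fallback sets out from 27 and comes back at 29.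
- PPTS first closes ring A to give the keto spiro-lactone F4, which removes the retro-aldol risk.
- Dimethylsulfonium methylide (Me3SI, KHMDS, THF) attacks only the ketone and gives the spiro-epoxide F5.
- PhSeSePh with NaBH4 in ethanol opens F5 at its CH2 group to give the β-hydroxy selenide F6.
- Bu3SnH (1 equiv) with AIBN in benzene at 80 °C replaces selenium by hydrogen and gives 29.

## Further compounds
F1 | step 6 | trimethylsilyl dienol ether of 6 | CC1=C(O[Si](C)(C)C)C(C)=C(COCOC)[C@@H](CO[Si](C)(C)C(C)(C)C)[C@@H]1C(C)=C
F2 | step 6 | bicyclic trimethylsilyl enol ether | C[C@]12C[C@H](C(=O)OC)[C@](COCOC)(C(C)=C1O[Si](C)(C)C)[C@@H](CO[Si](C)(C)C(C)(C)C)[C@@H]2C(C)=C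
F3 | step 19 | 2-acetyl ketone | C[C@]12C[C@@H]3C(=O)OC[C@]35[C@@](C)(C[C@H]6C(=O)[C@](CC(Sc7ccccc7)C(=O)OC)(C(C)=O)CC[C@@]56C2)C1=O
F4 | step 20 | keto spiro-lactone | C[C@]12C[C@@H]3C(=O)OC[C@]35[C@@](C)(C[C@H]6C(=O)[C@@]8(CC(Sc7ccccc7)C(=O)OC8(C)C)CC[C@@]56C2)C1=O
F5 | step 20 | ring B spiro-epoxide | C[C@]12C[C@@H]3C(=O)OC[C@]35[C@@](C)(C[C@H]6[C@]9(CO9)[C@@]8(CC(Sc7ccccc7)C(=O)OC8(C)C)CC[C@@]56C2)C1=O
F6 | step 20 | β-hydroxy selenide | C[C@]12C[C@@H]3C(=O)OC[C@]35[C@@](C)(C[C@H]6[C@@](C[Se]c9ccccc9)(O)[C@@]8(CC(Sc7ccccc7)C(=O)OC8(C)C)CC[C@@]56C2)C1=O
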